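**Retrosynthetic overview**

- Late bonds: Wittig olefination of C15 phosphonium salt 29 with trienal 24; Suzuki coupling of alkenylboronate 16 with bromobutenolide 23 (C8–C9); Sonogashira/5-exo-dig lactonization for the butenolide (ring B); enol triflate Sonogashira for the hydroxycyclohexene (ring C, bought as actinol).
- Ring A (the trihydroxycyclohexane: C1 = CMe2, C2 = CH2, C3 = CHOH, C4 = CH2, C5 = C(Me)OH, C6 = C(OH) bearing C7=C8) is made de novo from the acyclic dienol 9 in one operation: an anionic oxy-Cope rearrangement forms C1–C6, then a ring-closing aldol forms C3–C4.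
- Enabling feature: in ring A, C3 is both the carbinol of a β-hydroxy ketone C3–C4–C5 (C5 carried as a ketone) and, as its aldehyde, the carbonyl end of the δ,ε-unsaturated array C3–C2–C1–C6–C7=C8. That array is the oxy-Cope retron, so the vinyl group on quaternary C6 is a product of the rearrangement.
- Stereochemistry: one carbinol is set by catalysis (step 4) and relayed to C6 (chair oxy-Cope), back to C3 (aldol) and on to C5 (methyl addition).
- Order of ring formation: ring A (step 5), ring B (step 13); ring C is purchased.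

Key step: step 5

Remark on the chemistry: (4R,6R)-actinol (25) and (E)-3-methylpent-2-en-4-yn-1-ol (19) are taken as commercial carotenoid building blocks. Locants are carotenoid-type as defined above; primed locants belong to the alkyne half.

**Step 1**
Reactants: 1 ethyl vinyl ether; 2 acrolein
Product: 4 2-ethoxypenta-1,4-dien-3-ol (racemic), via (1-ethoxyvinyl)lithium 3 (not isolated)
Conditions: 1, t-BuLi, THF, −78 → 0 °C; then 2, −78 °C; aq. NH4Cl
Reagents that add atoms: none
Why: α-Lithiation of the enol ether gives an acetyl anion equivalent that adds 1,2 to the enal (acyl-anion-equivalent addition); the carbinol centre is erased in step 3, so no control is needed.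

**Step 2**
Reactants: 4 2-ethoxypenta-1,4-dien-3-ol
Product: 6 3-[(4-methoxybenzyl)oxy]pent-4-en-2-one (racemic), via dienyl PMB ether 5 (not isolated)
Conditions: NaH, 4-methoxybenzyl chloride, Bu4NI (cat.), THF/DMF, 0 → 23 °C; then aq. oxalic acid, THF, 0 °C
Reagents that add atoms: 4-methoxybenzyl chloride, COc1ccc(CCl)cc1; water, O
Why: Williamson etherification followed by mild hydrolysis of the 2-ethoxy enol ether should unmask the methyl ketone without moving the vinyl group into conjugation.

**Step 3**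
Reactants: 6 3-[(4-methoxybenzyl)oxy]pent-4-en-2-one
Product: 7 tert-butyl({3-[(4-methoxybenzyl)oxy]penta-2,4-dien-2-yl}oxy)dimethylsilane (E/Z mixture)
Conditions: TBSOTf, Et3N, CH2Cl2, 0 → 23 °C
Reagents that add atoms: tert-butyldimethylsilyl triflate, CC(C)(C)[Si](C)(C)OS(=O)(=O)C(F)(F)F
Why: Soft enolization (silyl dienol ether formation) should remove the allylic, α-oxygenated C–H and give the conjugated 2-silyloxy diene; both enol ether geometries serve, because this double bond is consumed in step 4.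

**Step 4**
Reactants: 7 silyl dienol ether; 8 3-methylbut-2-enal (prenal)
Product: 9 (3Z,6S)-6-hydroxy-3-[(4-methoxybenzyl)oxy]-8-methylnona-3,7-dien-2-one
Conditions: SiCl4 (1.1 equiv), chiral binaphthyldiamine-derived bisphosphoramide (5 mol%; the enantiomer that gives the 6S alcohol), i-Pr2NEt (cat.), CH2Cl2, −78 °C; aq. NaHCO3
Reagents that add atoms: none
Why: Catalytic enantioselective vinylogous Mukaiyama aldol addition: the diene should attack through its unsubstituted terminus (the internal carbon is fully substituted), the catalyst sets the (S)-carbinol by face selection on the aldehyde, and reaction through the s-trans diene should give the (Z)-enol ether with acetyl trans to the new chain.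

**Step 5**
Reactants: 9 (3Z,6S)-6-hydroxy-3-[(4-methoxybenzyl)oxy]-8-methylnona-3,7-dien-2-one
Product: 12 (2R,5S)-5-hydroxy-2-[(4-methoxybenzyl)oxy]-3,3-dimethyl-2-vinylcyclohexan-1-one, via dipotassium alkoxide enolate 10 (not isolated), via dipotassium bis-enolate 11 (not isolated)
Conditions: KN(SiMe3)2 (2.3 equiv), 18-crown-6 (2.5 equiv), THF, −78 → 23 °C; aq. NH4Cl at −40 °C
Reagents that add atoms: none
Why: Two equivalents of base convert 9 into dianion 10 (C3 alkoxide plus the C4=C5 enolate; the enolate removes the acceptor that would otherwise allow retro-vinylogous-aldol scrambling of the carbinol), and the alkoxide-accelerated [3,3] shift (anionic oxy-Cope rearrangement) across C1=C2–C3–C8–C7=C6 forms the C1–C6 bond between two fully substituted carbons while breaking C3–C8, which releases the C7=C8 vinyl group and gives bis-enolate 11. Proton shuttling by HN(SiMe3)2 then exposes the C3 aldehyde next to the C4 ketone enolate, which closes ring A by a 6-(enolexo)-exo-trig intramolecular aldol addition; the closest known reaction types are tandem anionic oxy-Cope/aldol sequences and chirality-transferring oxy-Cope constructions of quaternary centres. C6 is set by chirality transfer from the (S)-carbinol through a chair transition state in which the alkoxide must be equatorial, because the (Z)-methyl on C1 would clash 1,3-diaxially with an axial group on C3, while the (Z)-enol ether places the PMB ether axial and C5 equatorial. C3 is re-formed under reversible (retro-aldol) conditions and should settle cis to the C6 oxygen, with the aldolate oxygen equatorial (an axial one would meet the axial C1 methyl) and the C6 ether axial, turned away from the enolate oxygen of the crown-ether-separated potassium enolate. The step needs rearrangement over fragmentation (secured by the dianion), chair over boat (secured by the C1 gem-dimethyl group) and aldol through the ketone enolate (only this closure gives a six-membered ring).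

**Step 6**
Reactants: 12 (2R,5S)-5-hydroxy-2-[(4-methoxybenzyl)oxy]-3,3-dimethyl-2-vinylcyclohexan-1-one
Product: 13 (1S,3R,4R)-4-[(4-methoxybenzyl)oxy]-3,5,5-trimethyl-4-vinylcyclohexane-1,3-diol
Conditions: CeCl3 (anhydrous), MeMgBr (4 equiv), THF, −78 → 0 °C; aq. NH4Cl
Reagents that add atoms: methylmagnesium bromide, C[Mg]Br
Why: Organocerium 1,2-addition to the hindered, enolizable ketone; with the C3 oxygen equatorial one C1 methyl is axial and blocks its face, so methyl should enter equatorially and leave the new C5 hydroxyl axial, trans to the C6 oxygen.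

**Step 7**
Reactants: 13 diol
Product: 14 (1R,2R,4S)-2,4-dihydroxy-1-[(4-methoxybenzyl)oxy]-2,6,6-trimethylcyclohexane-1-carbaldehyde
Conditions: O3, CH2Cl2/MeOH, −78 °C; then Me2S, −78 → 23 °C
Reagents that add atoms: ozone, [O-][O+]=O
Why: Ozonolysis should cleave the only alkene (the anisyl ring reacts far more slowly at −78 °C) to the α-alkoxy aldehyde, whose C6 oxygen stays protected so that no α-ketol shift can occur; no stereocentre is touched.

**Step 8**
Reactants: 14 aldehyde
Product: 15 (1S,3R,4R)-4-[(4-methoxybenzyl)oxy]-3,5,5-trimethyl-4-[(E)-2-(4,4,5,5-tetramethyl-1,3,2-dioxaborolan-2-yl)vinyl]cyclohexane-1,3-diol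
Conditions: CrCl2 (8 equiv), Cl2CHB(pin) (2 equiv), LiI (4 equiv), THF, 23 °C
Reagents that add atoms: 2-(dichloromethyl)-4,4,5,5-tetramethyl-1,3,2-dioxaborolane, ClC(Cl)B1OC(C)(C)C(C)(C)O1
Why: Takai–Utimoto-type CrCl2-mediated borylolefination: the geminal dichromium reagent adds to the hindered aldehyde and eliminates to the (E)-alkenylboronate, and free hydroxyl groups are tolerated.

**Step 9**
Reactants: 15 PMB-protected alkenylboronate
Product: 16 (1S,3R,4R)-3,5,5-trimethyl-4-[(E)-2-(4,4,5,5-tetramethyl-1,3,2-dioxaborolan-2-yl)vinyl]cyclohexane-1,3,4-triol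
Conditions: DDQ (1.5 equiv), CH2Cl2/pH 7 buffer (10:1), 0 °C
Reagents that add atoms: none
Why: Oxidative PMB ether cleavage should free the tertiary C6 hydroxyl before any polyene is present, the alkenylboronate being inert to DDQ.

**Step 10**
Reactants: 17 propiolic acid
Product: 18 (E)-2,3-dibromoacrylic acid
Conditions: Br2, CHCl3, 0 → 23 °C
Reagents that add atoms: bromine, BrBr
Why: Anti bromination of the alkynoic acid places the C3 bromine cis to the carboxyl group, the geometry needed for the lactonization in step 13.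

**Step 11**
Reactants: 19 (E)-3-methylpent-2-en-4-yn-1-ol
Product: 20 (E)-3-methylpent-2-en-4-ynal
Conditions: MnO2, CH2Cl2, 23 °C; used as a solution
Reagents that add atoms: none
Why: Allylic oxidation with MnO2 should give the enynal with retention of the (E)-alkene.

**Step 12**
Reactants: 20 (E)-3-methylpent-2-en-4-ynal
Product: 21 (2E,4E)-5-methylhepta-2,4-dien-6-ynal
Conditions: (triphenylphosphoranylidene)acetaldehyde (1.0 equiv), toluene, 60 °C
Reagents that add atoms: (triphenylphosphoranylidene)acetaldehyde, O=CC=P(c1ccccc1)(c1ccccc1)c1ccccc1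
Why: Wittig olefination with the stabilised formylmethylene ylide should give the (E)-enal, and one equivalent of ylide limits double homologation.

**Step 13**
Reactants: 18 (E)-2,3-dibromoacrylic acid; 21 (2E,4E)-5-methylhepta-2,4-dien-6-ynal
Product: 23 (2E,4E)-6-[(2Z)-4-bromo-5-oxofuran-2(5H)-ylidene]-5-methylhexa-2,4-dienal, via bromoenynoic acid 22 (not isolated)
Conditions: PdCl2(PPh3)2 (5 mol%), CuI (10 mol%), Et3N, MeCN, 23 °C
Reagents that add atoms: none
Why: Tandem Sonogashira coupling at the more reactive β-C–Br bond and 5-exo-dig lactonization of the resulting (Z)-2-en-4-ynoic acid (anti oxymetalation, then protodemetalation) should close ring B and fix the (Z)-ylidene geometry.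

**Step 14**
Reactants: 16 alkenylboronate triol; 23 bromobutenolide
Product: 24 (2E,4E)-5-methyl-6-[(2Z)-5-oxo-4-{(E)-2-[(1R,2R,4S)-1,2,4-trihydroxy-2,6,6-trimethylcyclohexyl]vinyl}furan-2(5H)-ylidene]hexa-2,4-dienal
Conditions: Pd(PPh3)4 (5 mol%), TlOEt (1.8 equiv), THF/H2O (3:1), 23 °C
Reagents that add atoms: none
Why: Suzuki–Miyaura coupling of the activated α-bromobutenolide with the alkenylboronate should join C8 to C9 with retention at both partners, the thallium base allowing room temperature and sparing the base-sensitive enol lactone.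

**Step 15**
Reactants: 25 (4R,6R)-4-hydroxy-2,2,6-trimethylcyclohexan-1-one (actinol)
Product: 26 (4R,6R)-2,2,6-trimethyl-4-[(triethylsilyl)oxy]cyclohexan-1-one
Conditions: Et3SiCl, imidazole, DMF, 0 → 23 °C
Reagents that add atoms: chlorotriethylsilane, CC[Si](Cl)(CC)CC
Why: Standard silyl ether formation protects the carbinol, which is bought with the (R) configuration of C3′.

**Step 16**
Reactants: 26 TES-actinol
Product: 27 (4R)-2,6,6-trimethyl-4-[(triethylsilyl)oxy]cyclohex-1-en-1-yl trifluoromethanesulfonate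
Conditions: LiN(i-Pr)2, THF, −78 → 0 °C; then PhNTf2, −78 → 23 °C
Reagents that add atoms: N-phenylbis(trifluoromethanesulfonimide), O=S(=O)(N(c1ccccc1)S(=O)(=O)C(F)(F)F)C(F)(F)F
Why: Deprotonation can occur only at C6 of the ketone (C2 is quaternary) and O-triflation of the enolate gives the enol triflate; the C6 stereocentre is erased on purpose and the carbinol is untouched.

**Step 17**
Reactants: 27 enol triflate; 19 (E)-3-methylpent-2-en-4-yn-1-ol
Product: 28 (2E)-3-methyl-5-{(4R)-2,6,6-trimethyl-4-[(triethylsilyl)oxy]cyclohex-1-en-1-yl}pent-2-en-4-yn-1-ol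
Conditions: Pd(PPh3)4 (5 mol%), CuI (10 mol%), Et3N, DMF, 23 → 50 °C
Reagents that add atoms: none
Why: Sonogashira coupling of the hindered enol triflate with the terminal enyne should build the ene-yne of ring C with retention of the (E)-alkene.

**Step 18**
Reactants: 28 dienynol
Product: 29 {(2E)-5-[(4R)-4-hydroxy-2,6,6-trimethylcyclohex-1-en-1-yl]-3-methylpent-2-en-4-yn-1-yl}triphenylphosphonium bromide
Conditions: PPh3·HBr, MeOH, 23 °C
Reagents that add atoms: triphenylphosphine hydrobromide, [Br-].c1ccc([PH+](c2ccccc2)c2ccccc2)cc1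
Why: Substitution of the allylic alcohol by PPh3·HBr (allylic phosphonium salt formation) should give the primary salt, and the acidic methanol removes the TES group in the same flask.

**Step 19**
Reactants: 29 C15 phosphonium bromide; 24 trienal
Product: 32 CNP0163979.1 (target), via phosphorus ylide 30 (not isolated), via new-bond Z isomer 31 (not isolated)
Conditions: 29 (1.3 equiv), NaN(SiMe3)2 (2.6 equiv), THF, −78 °C; add 24, −78 → 0 °C; aq. NH4Cl; then I2 (2 mol%), CH2Cl2, 23 °C, dark
Reagents that add atoms: none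
Why: Wittig olefination of the semi-stabilised allylic ylide with the trienal forms the last double bond as an E/Z mixture, and iodine-catalysed equilibration of this disubstituted alkene should funnel isomer 31 into the all-E chain, while the ring-fixed (Z)-ylidene lactone geometry and all stereocentres are unaffected.

**Compound list**

1 | ethyl vinyl ether | C=COCC | starting material
2 | acrolein | C=CC=O | starting material
3 | (1-ethoxyvinyl)lithium | [Li]C(=C)OCC | intermediate (not isolated)
4 | 2-ethoxypenta-1,4-dien-3-ol (racemic) | C=CC(O)C(=C)OCC | intermediate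
5 | 1-{[(2-ethoxypenta-1,4-dien-3-yl)oxy]methyl}-4-methoxybenzene (racemic) | C=CC(OCc1ccc(OC)cc1)C(=C)OCC | intermediate (not isolated)
6 | 3-[(4-methoxybenzyl)oxy]pent-4-en-2-one (racemic) | CC(=O)C(OCc1ccc(OC)cc1)C=C | intermediate
7 | tert-butyl({3-[(4-methoxybenzyl)oxy]penta-2,4-dien-2-yl}oxy)dimethylsilane (E/Z mixture) | CC(O[Si](C)(C)C(C)(C)C)=C(OCc1ccc(OC)cc1)C=C | intermediate
8 | 3-methylbut-2-enal | CC(C)=CC=O | starting material
9 | (3Z,6S)-6-hydroxy-3-[(4-methoxybenzyl)oxy]-8-methylnona-3,7-dien-2-one | CC(=O)/C(OCc1ccc(OC)cc1)=C/C[C@H](O)C=C(C)C | intermediate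
10 | dipotassium (3Z,6S)-3-[(4-methoxybenzyl)oxy]-8-methylnona-1,3,7-triene-2,6-diolate | [K+].[K+].C=C([O-])/C(OCc1ccc(OC)cc1)=C/C[C@H]([O-])C=C(C)C | intermediate (not isolated)
11 | dipotassium (4R)-4-[(4-methoxybenzyl)oxy]-3,3-dimethyl-4-vinylhexa-1,5-diene-1,5-diolate | [K+].[K+].C=C[C@](OCc1ccc(OC)cc1)(C(=C)[O-])C(C)(C)C=C[O-] | intermediate (not isolated)
12 | (2R,5S)-5-hydroxy-2-[(4-methoxybenzyl)oxy]-3,3-dimethyl-2-vinylcyclohexan-1-one | C=C[C@@]1(OCc2ccc(OC)cc2)C(C)(C)C[C@H](O)CC1=O | intermediate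
13 | (1S,3R,4R)-4-[(4-methoxybenzyl)oxy]-3,5,5-trimethyl-4-vinylcyclohexane-1,3-diol | C=C[C@@]1(OCc2ccc(OC)cc2)C(C)(C)C[C@H](O)C[C@@]1(C)O | intermediate
14 | (1R,2R,4S)-2,4-dihydroxy-1-[(4-methoxybenzyl)oxy]-2,6,6-trimethylcyclohexane-1-carbaldehyde | O=C[C@@]1(OCc2ccc(OC)cc2)C(C)(C)C[C@H](O)C[C@@]1(C)O | intermediate
15 | (1S,3R,4R)-4-[(4-methoxybenzyl)oxy]-3,5,5-trimethyl-4-[(E)-2-(4,4,5,5-tetramethyl-1,3,2-dioxaborolan-2-yl)vinyl]cyclohexane-1,3-diol | CC1(C)OB(/C=C/[C@@]2(OCc3ccc(OC)cc3)C(C)(C)C[C@H](O)C[C@@]2(C)O)OC1(C)C | intermediate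
16 | (1S,3R,4R)-3,5,5-trimethyl-4-[(E)-2-(4,4,5,5-tetramethyl-1,3,2-dioxaborolan-2-yl)vinyl]cyclohexane-1,3,4-triol | CC1(C)OB(/C=C/[C@@]2(O)C(C)(C)C[C@H](O)C[C@@]2(C)O)OC1(C)C | intermediate
17 | propiolic acid | C#CC(=O)O | starting material
18 | (E)-2,3-dibromoacrylic acid | OC(=O)/C(Br)=C\Br | intermediate
19 | (E)-3-methylpent-2-en-4-yn-1-ol | C#C/C(C)=C/CO | starting material
20 | (E)-3-methylpent-2-en-4-ynal | C#C/C(C)=C/C=O | intermediate
21 | (2E,4E)-5-methylhepta-2,4-dien-6-ynal | C#C/C(C)=C/C=C/C=O | intermediate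
22 | (2E,6E,8E)-2-bromo-6-methyl-10-oxodeca-2,6,8-trien-4-ynoic acid | OC(=O)/C(Br)=C\C#C/C(C)=C/C=C/C=O | intermediate (not isolated)
23 | (2E,4E)-6-[(2Z)-4-bromo-5-oxofuran-2(5H)-ylidene]-5-methylhexa-2,4-dienal | O=C/C=C/C=C(C)/C=C1C=C(Br)C(=O)O/1 | intermediate
24 | (2E,4E)-5-methyl-6-[(2Z)-5-oxo-4-{(E)-2-[(1R,2R,4S)-1,2,4-trihydroxy-2,6,6-trimethylcyclohexyl]vinyl}furan-2(5H)-ylidene]hexa-2,4-dienal | O=C/C=C/C=C(C)/C=C1C=C(/C=C/[C@@]2(O)C(C)(C)C[C@H](O)C[C@@]2(C)O)C(=O)O/1 | intermediate
25 | (4R,6R)-4-hydroxy-2,2,6-trimethylcyclohexan-1-one | CC1(C)C[C@H](O)C[C@@H](C)C1=O | starting material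
26 | (4R,6R)-2,2,6-trimethyl-4-[(triethylsilyl)oxy]cyclohexan-1-one | CC1(C)C[C@H](O[Si](CC)(CC)CC)C[C@@H](C)C1=O | intermediate
27 | (4R)-2,6,6-trimethyl-4-[(triethylsilyl)oxy]cyclohex-1-en-1-yl trifluoromethanesulfonate | CC1=C(OS(=O)(=O)C(F)(F)F)C(C)(C)C[C@H](O[Si](CC)(CC)CC)C1 | intermediate
28 | (2E)-3-methyl-5-{(4R)-2,6,6-trimethyl-4-[(triethylsilyl)oxy]cyclohex-1-en-1-yl}pent-2-en-4-yn-1-ol | CC1=C(C#C/C(C)=C/CO)C(C)(C)C[C@H](O[Si](CC)(CC)CC)C1 | intermediate
29 | {(2E)-5-[(4R)-4-hydroxy-2,6,6-trimethylcyclohex-1-en-1-yl]-3-methylpent-2-en-4-yn-1-yl}triphenylphosphonium bromide | CC1=C(C#C/C(C)=C/C[P+](c2ccccc2)(c2ccccc2)c2ccccc2)C(C)(C)C[C@H](O)C1.[Br-] | intermediate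
30 | sodium alkoxide of the ylide from 29 | CC1=C(C#C/C(C)=C/C=P(c2ccccc2)(c2ccccc2)c2ccccc2)C(C)(C)C[C@H]([O-])C1.[Na+] | intermediate (not isolated)
31 | isomer of the target with Z geometry at the double bond formed in step 19 | CC1=C(C#C/C(C)=C/C=C\C=C\C=C(C)\C=C2C=C(/C=C/[C@@]3(O)C(C)(C)C[C@H](O)C[C@@]3(C)O)C(=O)O\2)C(C)(C)C[C@H](O)C1 | intermediate (not isolated)
32 | CNP0163979.1 | CC1=C(C#C/C(C)=C/C=C/C=C/C=C(C)/C=C2C=C(/C=C/[C@@]3(O)C(C)(C)C[C@H](O)C[C@@]3(C)O)C(=O)O/2)C(C)(C)C[C@H](O)C1 | target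

**Step count and risks**

Total steps: 19. Longest linear sequence: 11 steps (steps 1–9, 14, 19).

Steps most likely to fail:

1. Step 5. What may go wrong: fragmentation of the alkoxide (retro-vinylogous aldol) or a boat transition state eroding the chirality transfer to C6, and incomplete facial bias in the ring-closing aldol giving C3 epimers. Fallback (sets out from 9, returns at 12): silylation of 9 (TBSOTf, 2,6-lutidine) gives (3Z,6S)-6-[(tert-butyldimethylsilyl)oxy]-3-[(4-methoxybenzyl)oxy]-8-methylnona-3,7-dien-2-one F1. A neutral thermal silyloxy-Cope rearrangement (toluene, 160 °C, sealed tube), in which no alkoxide is present and the bulky silyloxy group is held equatorial, gives the silyl enol ether (3R)-3-{(3E)-4-[(tert-butyldimethylsilyl)oxy]-2-methylbut-3-en-2-yl}-3-[(4-methoxybenzyl)oxy]pent-4-en-2-one F2. Hydrolysis (AcOH, THF/H2O) gives the keto aldehyde (4R)-4-acetyl-4-[(4-methoxybenzyl)oxy]-3,3-dimethylhex-5-enal F3. A separate proline-catalysed 6-enolexo aldol cyclization, with the proline enantiomer chosen to reinforce the substrate bias for the 5S carbinol, then gives 12.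

2. Step 4. What may go wrong: low enantioselectivity, attack through the internal diene carbon or hetero-Diels–Alder consumption of the electron-rich diene, and leakage to the (E)-enol ether. Fallback (sets out from 8, returns at 9): Roskamp homologation of 8 with ethyl diazoacetate (SnCl2 cat., CH2Cl2) gives ethyl 5-methyl-3-oxohex-4-enoate F4. Noyori hydrogenation of the ketone (RuCl2[(R)-BINAP], H2, EtOH) gives ethyl (3S)-3-hydroxy-5-methylhex-4-enoate F5. Silylation (TBSCl, imidazole) gives ethyl (3S)-3-[(tert-butyldimethylsilyl)oxy]-5-methylhex-4-enoate F6, and partial reduction (i-Bu2AlH, CH2Cl2, −78 °C) gives (3S)-3-[(tert-butyldimethylsilyl)oxy]-5-methylhex-4-enal F7. Horner–Wadsworth–Emmons olefination of F7 with dimethyl {1-[(4-methoxybenzyl)oxy]-2-oxopropyl}phosphonate F8 (from dimethyl (1-diazo-2-oxopropyl)phosphonate and 4-methoxybenzyl alcohol by Rh2(OAc)4-catalysed O–H insertion; Ba(OH)2, wet THF) gives the silyl ether F1 with acetyl trans to the chain. HF·pyridine then gives 9.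

3. Step 6. What may go wrong: poor facial selectivity (the axial C1 methyl on one face competes with the axial C6 ether on the other), enolization, or retro-aldol opening of the metal aldolate. Fallback (sets out from 12, returns at 13): silylation (Et3SiCl, imidazole) gives (2R,5S)-2-[(4-methoxybenzyl)oxy]-3,3-dimethyl-5-[(triethylsilyl)oxy]-2-vinylcyclohexan-1-one F9. Corey–Chaykovsky methylenation with dimethylsulfoxonium methylide (Me3S(O)I, NaH, DMSO), which delivers the methylene equatorially under thermodynamic control, gives the spiro-epoxide (3S,4R,7S)-4-[(4-methoxybenzyl)oxy]-5,5-dimethyl-7-[(triethylsilyl)oxy]-4-vinyl-1-oxaspiro[2.5]octane F10. Hydride opening at the CH2 terminus (LiBHEt3, THF) gives (1R,2R,5S)-2-[(4-methoxybenzyl)oxy]-1,3,3-trimethyl-5-[(triethylsilyl)oxy]-2-vinylcyclohexan-1-ol F11. Desilylation (pyridinium p-toluenesulfonate, MeOH) then gives 13.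

**Further compounds**

F1 | step 5 | (3Z,6S)-6-[(tert-butyldimethylsilyl)oxy]-3-[(4-methoxybenzyl)oxy]-8-methylnona-3,7-dien-2-one | CC(=O)/C(OCc1ccc(OC)cc1)=C/C[C@H](O[Si](C)(C)C(C)(C)C)C=C(C)C
F2 | step 5 | (3R)-3-{(3E)-4-[(tert-butyldimethylsilyl)oxy]-2-methylbut-3-en-2-yl}-3-[(4-methoxybenzyl)oxy]pent-4-en-2-one | C=C[C@](OCc1ccc(OC)cc1)(C(C)=O)C(C)(C)/C=C/O[Si](C)(C)C(C)(C)C
F3 | step 5 | (4R)-4-acetyl-4-[(4-methoxybenzyl)oxy]-3,3-dimethylhex-5-enal | C=C[C@](OCc1ccc(OC)cc1)(C(C)=O)C(C)(C)CC=O
F4 | step 4 | ethyl 5-methyl-3-oxohex-4-enoate | CCOC(=O)CC(=O)C=C(C)C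
F5 | step 4 | ethyl (3S)-3-hydroxy-5-methylhex-4-enoate | CCOC(=O)C[C@H](O)C=C(C)C
F6 | step 4 | ethyl (3S)-3-[(tert-butyldimethylsilyl)oxy]-5-methylhex-4-enoate | CCOC(=O)C[C@H](O[Si](C)(C)C(C)(C)C)C=C(C)C
F7 | step 4 | (3S)-3-[(tert-butyldimethylsilyl)oxy]-5-methylhex-4-enal | O=CC[C@H](O[Si](C)(C)C(C)(C)C)C=C(C)C
F8 | step 4 | dimethyl {1-[(4-methoxybenzyl)oxy]-2-oxopropyl}phosphonate | COP(=O)(OC)C(OCc1ccc(OC)cc1)C(C)=O
F9 | step 6 | (2R,5S)-2-[(4-methoxybenzyl)oxy]-3,3-dimethyl-5-[(triethylsilyl)oxy]-2-vinylcyclohexan-1-one | C=C[C@@]1(OCc2ccc(OC)cc2)C(C)(C)C[C@H](O[Si](CC)(CC)CC)CC1=O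
F10 | step 6 | (3S,4R,7S)-4-[(4-methoxybenzyl)oxy]-5,5-dimethyl-7-[(triethylsilyl)oxy]-4-vinyl-1-oxaspiro[2.5]octane | C=C[C@@]1(OCc2ccc(OC)cc2)C(C)(C)C[C@H](O[Si](CC)(CC)CC)C[C@@]1(C3)O3
F11 | step 6 | (1R,2R,5S)-2-[(4-methoxybenzyl)oxy]-1,3,3-trimethyl-5-[(triethylsilyl)oxy]-2-vinylcyclohexan-1-ol | C=C[C@@]1(OCc2ccc(OC)cc2)C(C)(C)C[C@H](O[Si](CC)(CC)CC)C[C@@]1(C)O
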